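**Retrosynthetic overview**
1. The two acyl groups are cut last (C3–O senecioate, C9–O angelate). C9–O comes from hydroxylation of the C8 ketone enolate, and the isopropenyl C11=C13 from methylenation of a C11 methyl ketone.
2. Ring B is opened at C7–C8 (aldol addition of the C11 methyl ketone to a C8 aldehyde). C3–O and C15 on ring A come from a C4 ketone (methylenation, allylic oxidation, reagent-controlled reduction, hydrogen-atom-transfer hydrogenation).
3. The strategy rests on the vicinal pair C10 (H, C9) / C5 (quaternary: C14 methyl, C6) at the fusion of rings A and B, with C9 and C6 cis on ring A and C14 trans to C9. It is cut at C10–C9 and C5–C14 to a 2-alkylcyclohex-2-enone, vinylmagnesium bromide and iodomethane.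
4. The enone comes from 2-iodocyclohex-2-enone and the 9-BBN adduct of 2-methyl-2-vinyl-1,3-dioxolane by B-alkyl Suzuki coupling.
5. Ring order: ring A is the starting cyclohexenone ring and is kept throughout; ring B is closed in step 12.

Key step: step 3

Convention: eremophilane numbering is used for all intermediates (ring A = C1–C5 and C10, ring B = C5–C10, C14 = methyl on C5, C15 = carbon on C4, C11–C13 = side chain on C7); β is the face of C14.
Assumption 1: the ligand enantiomer written in step 3 is assumed, by analogy with 2-unsubstituted cyclohexenones, to deliver the vinyl group to the Si face of C3 of enone 5 (giving 3R); if the sense proved opposite, the mirror-image ligand would be used.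
Assumption 2: 2-methyl-2-vinyl-1,3-dioxolane (the ethylene ketal of but-3-en-2-one) is taken as a commercial starting material.

**Route**

Step 1
Reactants: 1 cyclohex-2-en-1-one
Product: 2 2-iodocyclohex-2-en-1-one
Conditions: I2, pyridine, CH2Cl2, 0 °C → rt
Reagents that add atoms: iodine, II
Why: α-Iodination of the enone by a Morita–Baylis–Hillman-type addition–elimination (pyridine adds at C3, the enolate is iodinated, pyridine is eliminated) should give the 2-iodoenone.

Step 2
Reactants: 3 2-methyl-2-vinyl-1,3-dioxolane; 2 2-iodocyclohex-2-en-1-one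
Product: 5 2-[2-(2-methyl-1,3-dioxolan-2-yl)ethyl]cyclohex-2-en-1-one, via B-alkyl-9-BBN adduct 4 (not isolated)
Conditions: 3, 9-BBN dimer, THF, 0 °C → rt; then 2, PdCl2(dppf) (5 mol %), AsPh3, Cs2CO3, DMF/H2O, rt
Reagents that add atoms: none
Why: 9-BBN adds anti-Markovnikov to the monosubstituted alkene (boron ends γ to the ketal oxygens, so no β-elimination), and B-alkyl Suzuki–Miyaura coupling of the borane with a 2-iodoenone under zerovalent palladium catalysis is a well-precedented way to 2-alkylcyclohexenones.

Step 3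
Reactants: 5 2-[2-(2-methyl-1,3-dioxolan-2-yl)ethyl]cyclohex-2-en-1-one; 6 vinylmagnesium bromide; 7 iodomethane
Product: 9 (2S,3R)-2-methyl-2-[2-(2-methyl-1,3-dioxolan-2-yl)ethyl]-3-vinylcyclohexan-1-one, via magnesium enolate 8 (not isolated)
Conditions: CuBr·SMe2 (5 mol %), (R)-1-[(S)-2-(diphenylphosphino)ferrocenyl]ethyldicyclohexylphosphine (6 mol %), 6 (2-MeTHF solution, slow addition), t-BuOMe, −78 °C; then 7 (excess), DMPU, −78 → 0 °C
Reagents that add atoms: vinylmagnesium bromide (6), C=C[Mg]Br; iodomethane (7), CI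
Why: The chiral monovalent copper–diphosphine complex is transmetalated by the Grignard reagent, forms a π-complex with the enone and adds oxidatively at the β-carbon to a trivalent copper σ-species, whose reductive elimination forms C10–C9 and releases magnesium enolate 8; DMPU-assisted SN2 methylation of 8 then forms C5–C14 in the same flask. The closest known reaction type is the copper-catalysed asymmetric conjugate addition of Grignard reagents to cyclic enones with in situ alkylation of the magnesium enolate, for which 2-substituted enones and vinyl nucleophiles are the less common partners. No ring is closed. C10 is set by the catalyst (vinyl to the Si face of C3 of the enone), and C5 by the substrate: in the tetrasubstituted enolate the C10 vinyl group lies pseudoaxial to avoid A(1,2) strain with the C5 chain, so iodomethane attacks axially from the opposite face and the methyl ends trans to vinyl (cis to H10), which is the cis relation of C9 and C6 that the cis-decalin needs. The step needs 1,4- over 1,2-addition (secured by copper catalysis, low temperature, slow addition and an ether solvent poor in THF), C- over O-methylation (soft iodomethane) and anti alkylation (secured by the C10 substituent).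

Step 4
Reactants: 9 (2S,3R)-2-methyl-2-[2-(2-methyl-1,3-dioxolan-2-yl)ethyl]-3-vinylcyclohexan-1-one
Product: 10 2-methyl-2-{2-[(1S,6R)-1-methyl-2-methylidene-6-vinylcyclohexyl]ethyl}-1,3-dioxolane
Conditions: Ph3PCH3Br, KOt-Bu, toluene, 90 °C
Reagents that add atoms: methyltriphenylphosphonium bromide, C[P+](c1ccccc1)(c1ccccc1)c1ccccc1.[Br-]
Why: Wittig methylenation of the hindered C4 ketone should tolerate forcing conditions because the flanking C5 is quaternary (nothing to epimerise) and the vinyl and ketal groups are inert to the ylide.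

Step 5
Reactants: 10 2-methyl-2-{2-[(1S,6R)-1-methyl-2-methylidene-6-vinylcyclohexyl]ethyl}-1,3-dioxolane
Product: 11 (3S,4R)-3-methyl-3-[2-(2-methyl-1,3-dioxolan-2-yl)ethyl]-2-methylidene-4-vinylcyclohexan-1-ol (both C3 epimers in eremophilane numbering)
Conditions: SeO2 (0.3 equiv), t-BuOOH, CH2Cl2, rt
Reagents that add atoms: selenium dioxide (catalytic oxygen carrier), O=[Se]=O; tert-butyl hydroperoxide, CC(C)(C)OO
Why: Riley allylic oxidation (ene reaction, then [2,3]-sigmatropic shift) of the 1,1-disubstituted alkene can only take place at C3 because C5 is quaternary, and the monosubstituted vinyl group is a much poorer ene partner; the C3 configuration is irrelevant since it is removed in step 6.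

Step 6
Reactants: 11 (3S,4R)-3-methyl-3-[2-(2-methyl-1,3-dioxolan-2-yl)ethyl]-2-methylidene-4-vinylcyclohexan-1-ol
Product: 12 (3S,4R)-3-methyl-3-[2-(2-methyl-1,3-dioxolan-2-yl)ethyl]-2-methylidene-4-vinylcyclohexan-1-one
Conditions: Dess–Martin periodinane, NaHCO3, CH2Cl2, 0 °C → rt
Reagents that add atoms: none
Why: Dess–Martin oxidation of the secondary allylic alcohols converges both epimers on one α-methylene ketone, which the neighbouring quaternary C5 should make stable enough to handle.

Step 7
Reactants: 12 (3S,4R)-3-methyl-3-[2-(2-methyl-1,3-dioxolan-2-yl)ethyl]-2-methylidene-4-vinylcyclohexan-1-one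
Product: 13 (1R,3S,4R)-3-methyl-3-[2-(2-methyl-1,3-dioxolan-2-yl)ethyl]-2-methylidene-4-vinylcyclohexan-1-ol (3α-OH)
Conditions: (S)-2-methyl-CBS-oxazaborolidine (0.2 equiv), catecholborane, toluene, −78 °C; then MeOH
Reagents that add atoms: none
Why: Corey–Bakshi–Shibata reduction sets C3 by reagent control, the alkenyl C4 side acting as the large and the C2 methylene as the small group so that the (S)-catalyst should give the (R)-alcohol (3α-OH), while catecholborane at −78 °C leaves the vinyl group untouched.

Step 8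
Reactants: 13 (1R,3S,4R)-3-methyl-3-[2-(2-methyl-1,3-dioxolan-2-yl)ethyl]-2-methylidene-4-vinylcyclohexan-1-ol
Product: 14 tert-butyl(dimethyl){[(1R,3S,4R)-3-methyl-3-[2-(2-methyl-1,3-dioxolan-2-yl)ethyl]-2-methylidene-4-vinylcyclohexyl]oxy}silane
Conditions: TBSCl, imidazole, DMAP (cat.), DMF, 40 °C
Reagents that add atoms: tert-butyldimethylsilyl chloride, CC(C)(C)[Si](C)(C)Cl
Why: Silylation protects the C3 hydroxyl until step 20 and gives a 3α substituent that later keeps ring A in the chair with C14 axial.

Step 9
Reactants: 14 tert-butyl(dimethyl){[(1R,3S,4R)-3-methyl-3-[2-(2-methyl-1,3-dioxolan-2-yl)ethyl]-2-methylidene-4-vinylcyclohexyl]oxy}silane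
Product: 16 2-[(1R,2S,4R)-4-(tert-butyldimethylsilyloxy)-2-methyl-2-[2-(2-methyl-1,3-dioxolan-2-yl)ethyl]-3-methylidenecyclohexyl]ethan-1-ol, via trialkylborane 15 (not isolated)
Conditions: disiamylborane (from BH3·THF and 2-methylbut-2-ene), THF, 0 °C; then NaOH, H2O2, 0 °C → rt
Reagents that add atoms: hydrogen peroxide, OO
Why: Hydroboration–oxidation with the bulky disiamylborane should pick the monosubstituted vinyl group over the 1,1-disubstituted alkene (flanked by quaternary C5 and the silyloxy-bearing C3) and place the hydroxyl anti-Markovnikov on C8.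

Step 10
Reactants: 16 2-[(1R,2S,4R)-4-(tert-butyldimethylsilyloxy)-2-methyl-2-[2-(2-methyl-1,3-dioxolan-2-yl)ethyl]-3-methylidenecyclohexyl]ethan-1-ol
Product: 17 4-[(1S,3R,6R)-3-(tert-butyldimethylsilyloxy)-6-(2-hydroxyethyl)-1-methyl-2-methylidenecyclohexyl]butan-2-one
Conditions: PPTS, acetone/H2O, 50 °C
Reagents that add atoms: water, O
Why: Acid-catalysed hydrolysis (transketalisation) of the dioxolane with PPTS is mild enough to leave the secondary silyl ether and the allylic system alone.

Step 11
Reactants: 17 4-[(1S,3R,6R)-3-(tert-butyldimethylsilyloxy)-6-(2-hydroxyethyl)-1-methyl-2-methylidenecyclohexyl]butan-2-one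
Product: 18 2-[(1R,2S,4R)-4-(tert-butyldimethylsilyloxy)-2-methyl-3-methylidene-2-(3-oxobutyl)cyclohexyl]acetaldehyde
Conditions: Dess–Martin periodinane, NaHCO3, CH2Cl2, 0 °C → rt
Reagents that add atoms: none
Why: Dess–Martin oxidation takes the primary alcohol to the C8 aldehyde under neutral conditions with no epimerisable centre at risk.

Step 12
Reactants: 18 2-[(1R,2S,4R)-4-(tert-butyldimethylsilyloxy)-2-methyl-3-methylidene-2-(3-oxobutyl)cyclohexyl]acetaldehyde
Product: 19 3α-(tert-butyldimethylsilyloxy)-8α-hydroxy-13-nor-10βH-eremophil-4(15)-en-11-one (cis-decalin with 7β-acetyl)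
Conditions: KOH (0.5 equiv), MeOH, 0 °C
Reagents that add atoms: none
Why: Reversible intramolecular aldol addition (6-enolexo-exo-trig) of the C7 ketone enolate to the C8 aldehyde should close ring B, since attack of the aldehyde enolate on the ketone gives a tertiary aldolate that reverts and the C12 enolate could only form an eight-membered ring; the acetyl-bearing C7 equilibrates to the equatorial 7β position because the 3α-silyloxy group holds ring A in the chair with C14 axial (in the other chair it would be syn-axial to C6), and the C8 carbinol configuration (expected equatorial) does not matter because C8 becomes the ketone in step 17.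

Step 13
Reactants: 19 3α-(tert-butyldimethylsilyloxy)-8α-hydroxy-13-nor-10βH-eremophil-4(15)-en-11-one
Product: 20 3α-(tert-butyldimethylsilyloxy)-8α-(triethylsilyloxy)-13-nor-10βH-eremophil-4(15)-en-11-one
Conditions: TESCl, imidazole, DMF, 0 °C → rt
Reagents that add atoms: chlorotriethylsilane, CC[Si](Cl)(CC)CC
Why: Silylation of the β-hydroxy ketone blocks retro-aldol cleavage and dehydration in the next two steps.

Step 14
Reactants: 20 3α-(tert-butyldimethylsilyloxy)-8α-(triethylsilyloxy)-13-nor-10βH-eremophil-4(15)-en-11-one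
Product: 21 3α-(tert-butyldimethylsilyloxy)-8α-(triethylsilyloxy)-13-nor-10βH-eremophilan-11-one (4β-methyl)
Conditions: Mn(dpm)3 (10 mol %), PhSiH3, t-BuOOH, i-PrOH, rt
Reagents that add atoms: none
Why: Mukaiyama-type hydrogen-atom-transfer hydrogenation (trivalent manganese hydride) gives the tertiary C4 radical, which should take up the second hydrogen to give the thermodynamically preferred epimer with C15 equatorial and cis to C14 (an axial C15 would be syn-axial to C9 in the locked cis-decalin), whereas a surface catalyst would add from the less hindered equatorial direction; the ketone and silyl ethers are not touched.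

Step 15
Reactants: 21 3α-(tert-butyldimethylsilyloxy)-8α-(triethylsilyloxy)-13-nor-10βH-eremophilan-11-one
Product: 22 3α-(tert-butyldimethylsilyloxy)-8α-(triethylsilyloxy)-10βH-eremophil-11-ene
Conditions: Zn, CH2Br2, TiCl4, THF, 0 °C (reagent aged); then 21, CH2Cl2, 0 °C → rt
Reagents that add atoms: dibromomethane, BrCBr
Why: Takai–Lombardo methylenation is non-basic, so the enolisable methyl ketone should be converted into the isopropenyl group without epimerising C7 or eliminating the β-silyloxy group.

Step 16
Reactants: 22 3α-(tert-butyldimethylsilyloxy)-8α-(triethylsilyloxy)-10βH-eremophil-11-ene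
Product: 23 3α-(tert-butyldimethylsilyloxy)-10βH-eremophil-11-en-8α-ol
Conditions: PPTS, MeOH/CH2Cl2, 0 °C → rt
Reagents that add atoms: none
Why: Acid-catalysed methanolysis cleaves the triethylsilyl ether much faster than the hindered secondary tert-butyldimethylsilyl ether at C3.

Step 17
Reactants: 23 3α-(tert-butyldimethylsilyloxy)-10βH-eremophil-11-en-8α-ol
Product: 24 3α-(tert-butyldimethylsilyloxy)-10βH-eremophil-11-en-8-one
Conditions: Dess–Martin periodinane, NaHCO3, CH2Cl2, 0 °C
Reagents that add atoms: none
Why: Buffered Dess–Martin oxidation should give the β,γ-unsaturated ketone without moving the isopropenyl double bond into conjugation, and C7 keeps its equatorial, thermodynamically preferred configuration.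

Step 18
Reactants: 24 3α-(tert-butyldimethylsilyloxy)-10βH-eremophil-11-en-8-one
Product: 26 3α-(tert-butyldimethylsilyloxy)-9β-hydroxy-10βH-eremophil-11-en-8-one, via sodium enolate 25 (not isolated)
Conditions: NaN(SiMe3)2 (1.1 equiv), THF, −78 °C; then 2-(phenylsulfonyl)-3-phenyloxaziridine, −78 °C; aq. NH4Cl
Reagents that add atoms: 2-(phenylsulfonyl)-3-phenyloxaziridine, O=S(=O)(c1ccccc1)N1OC1c1ccccc1
Why: Kinetic deprotonation by the bulky amide should occur at the C9 methylene and not at the tertiary C7–H (whose allylic activation needs a conformation with A(1,3) strain), and Davis oxidation of the enolate from the convex β face (the α face of ring B is covered by ring A) should give the equatorial 9β-hydroxyl cis to H10.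

Step 19
Reactants: 26 3α-(tert-butyldimethylsilyloxy)-9β-hydroxy-10βH-eremophil-11-en-8-one; 27 angelic acid [(Z)-2-methylbut-2-enoic acid]
Product: 29 9β-angeloyloxy-3α-(tert-butyldimethylsilyloxy)-10βH-eremophil-11-en-8-one, via mixed anhydride 28 (not isolated)
Conditions: 27, 2,4,6-trichlorobenzoyl chloride, Et3N, toluene, rt; then 26, toluene, rt → 60 °C
Reagents that add atoms: angelic acid (27), C/C=C(/C)C(=O)O
Why: Yamaguchi esterification, in which the alcohol attacks the less hindered angeloyl carbonyl of the mixed anhydride, is run without DMAP to limit Z → E isomerisation to the tiglate.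

Step 20
Reactants: 29 9β-angeloyloxy-3α-(tert-butyldimethylsilyloxy)-10βH-eremophil-11-en-8-one
Product: 30 9β-angeloyloxy-3α-hydroxy-10βH-eremophil-11-en-8-one
Conditions: HF·pyridine, pyridine, THF, 0 °C → rt
Reagents that add atoms: none
Why: Fluoride-mediated desilylation under buffered, weakly acidic conditions should spare the angelate, the α-acyloxy ketone and the isopropenyl group.

Step 21
Reactants: 30 9β-angeloyloxy-3α-hydroxy-10βH-eremophil-11-en-8-one; 31 3-methylbut-2-enoyl chloride
Product: 32 (3R,4R,5R,7R,9R,10S)-9β-angeloyloxy-3α-senecioyloxy-10βH-eremophil-11-en-8-one (CNP0164025.2)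
Conditions: 31, pyridine, DMAP (cat.), CH2Cl2, 0 °C
Reagents that add atoms: 3-methylbut-2-enoyl chloride (31), CC(C)=CC(Cl)=O
Why: Acylation of the equatorial secondary alcohol with the acid chloride and pyridine (nucleophilic catalysis) is used because pyridine, unlike Et3N, should not form the vinylketene that deconjugates the senecioyl unit.

**Compound list**
1 | cyclohex-2-en-1-one | O=C1C=CCCC1 | starting material
2 | 2-iodocyclohex-2-en-1-one | O=C1CCCC=C1I | intermediate
3 | 2-methyl-2-vinyl-1,3-dioxolane | C=CC1(C)OCCO1 | starting material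
4 | 9-[2-(2-methyl-1,3-dioxolan-2-yl)ethyl]-9-borabicyclo[3.3.1]nonane | CC1(CCB2C3CCCC2CCC3)OCCO1 | intermediate (not isolated)
5 | 2-[2-(2-methyl-1,3-dioxolan-2-yl)ethyl]cyclohex-2-en-1-one | O=C1CCCC=C1CCC1(C)OCCO1 | intermediate
6 | vinylmagnesium bromide | C=C[Mg]Br | starting material
7 | iodomethane | CI | starting material
8 | bromomagnesium (3R)-2-[2-(2-methyl-1,3-dioxolan-2-yl)ethyl]-3-vinylcyclohex-1-en-1-olate | C=C[C@H]1CCCC(O[Mg]Br)=C1CCC1(C)OCCO1 | intermediate (not isolated)
9 | (2S,3R)-2-methyl-2-[2-(2-methyl-1,3-dioxolan-2-yl)ethyl]-3-vinylcyclohexan-1-one | C=C[C@H]1CCCC(=O)[C@@]1(C)CCC1(C)OCCO1 | intermediate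
10 | 2-methyl-2-{2-[(1S,6R)-1-methyl-2-methylidene-6-vinylcyclohexyl]ethyl}-1,3-dioxolane | C=C[C@H]1CCCC(=C)[C@@]1(C)CCC1(C)OCCO1 | intermediate
11 | (3S,4R)-3-methyl-3-[2-(2-methyl-1,3-dioxolan-2-yl)ethyl]-2-methylidene-4-vinylcyclohexan-1-ol, carbinol epimers | C=C[C@H]1CCC(O)C(=C)[C@@]1(C)CCC1(C)OCCO1 | intermediate
12 | (3S,4R)-3-methyl-3-[2-(2-methyl-1,3-dioxolan-2-yl)ethyl]-2-methylidene-4-vinylcyclohexan-1-one | C=C[C@H]1CCC(=O)C(=C)[C@@]1(C)CCC1(C)OCCO1 | intermediate
13 | (1R,3S,4R)-3-methyl-3-[2-(2-methyl-1,3-dioxolan-2-yl)ethyl]-2-methylidene-4-vinylcyclohexan-1-ol | C=C[C@H]1CC[C@@H](O)C(=C)[C@@]1(C)CCC1(C)OCCO1 | intermediate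
14 | tert-butyldimethylsilyl ether of 13 | C=C[C@H]1CC[C@@H](O[Si](C)(C)C(C)(C)C)C(=C)[C@@]1(C)CCC1(C)OCCO1 | intermediate
15 | bis(3-methylbutan-2-yl)borane adduct of 14 at the vinyl terminus (C8–B) | CC(C)C(C)B(CC[C@H]1CC[C@@H](O[Si](C)(C)C(C)(C)C)C(=C)[C@@]1(C)CCC1(C)OCCO1)C(C)C(C)C | intermediate (not isolated)
16 | 2-[(1R,2S,4R)-4-(tert-butyldimethylsilyloxy)-2-methyl-2-[2-(2-methyl-1,3-dioxolan-2-yl)ethyl]-3-methylidenecyclohexyl]ethan-1-ol | OCC[C@H]1CC[C@@H](O[Si](C)(C)C(C)(C)C)C(=C)[C@@]1(C)CCC1(C)OCCO1 | intermediate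
17 | 4-[(1S,3R,6R)-3-(tert-butyldimethylsilyloxy)-6-(2-hydroxyethyl)-1-methyl-2-methylidenecyclohexyl]butan-2-one | OCC[C@H]1CC[C@@H](O[Si](C)(C)C(C)(C)C)C(=C)[C@@]1(C)CCC(C)=O | intermediate
18 | 2-[(1R,2S,4R)-4-(tert-butyldimethylsilyloxy)-2-methyl-3-methylidene-2-(3-oxobutyl)cyclohexyl]acetaldehyde | O=CC[C@H]1CC[C@@H](O[Si](C)(C)C(C)(C)C)C(=C)[C@@]1(C)CCC(C)=O | intermediate
19 | 3α-(tert-butyldimethylsilyloxy)-8α-hydroxy-13-nor-10βH-eremophil-4(15)-en-11-one (7β-acetyl cis-decalin; C8 epimer also usable) | CC(=O)[C@H]1C[C@@]2(C)[C@H](CC[C@@H](O[Si](C)(C)C(C)(C)C)C2=C)C[C@@H]1O | intermediate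
20 | 3α-(tert-butyldimethylsilyloxy)-8α-(triethylsilyloxy)-13-nor-10βH-eremophil-4(15)-en-11-one | CC(=O)[C@H]1C[C@@]2(C)[C@H](CC[C@@H](O[Si](C)(C)C(C)(C)C)C2=C)C[C@@H]1O[Si](CC)(CC)CC | intermediate
21 | 3α-(tert-butyldimethylsilyloxy)-8α-(triethylsilyloxy)-13-nor-10βH-eremophilan-11-one (4β-methyl) | CC(=O)[C@H]1C[C@@]2(C)[C@H](CC[C@@H](O[Si](C)(C)C(C)(C)C)[C@@H]2C)C[C@@H]1O[Si](CC)(CC)CC | intermediate
22 | 3α-(tert-butyldimethylsilyloxy)-8α-(triethylsilyloxy)-10βH-eremophil-11-ene | C=C(C)[C@H]1C[C@@]2(C)[C@H](CC[C@@H](O[Si](C)(C)C(C)(C)C)[C@@H]2C)C[C@@H]1O[Si](CC)(CC)CC | intermediate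
23 | 3α-(tert-butyldimethylsilyloxy)-10βH-eremophil-11-en-8α-ol | C=C(C)[C@H]1C[C@@]2(C)[C@H](CC[C@@H](O[Si](C)(C)C(C)(C)C)[C@@H]2C)C[C@@H]1O | intermediate
24 | 3α-(tert-butyldimethylsilyloxy)-10βH-eremophil-11-en-8-one | C=C(C)[C@H]1C[C@@]2(C)[C@H](CC[C@@H](O[Si](C)(C)C(C)(C)C)[C@@H]2C)CC1=O | intermediate
25 | sodium 3α-(tert-butyldimethylsilyloxy)-10βH-eremophila-8,11-dien-8-olate | C=C(C)[C@H]1C[C@@]2(C)[C@H](CC[C@@H](O[Si](C)(C)C(C)(C)C)[C@@H]2C)C=C1[O-].[Na+] | intermediate (not isolated)
26 | 3α-(tert-butyldimethylsilyloxy)-9β-hydroxy-10βH-eremophil-11-en-8-one | C=C(C)[C@H]1C[C@@]2(C)[C@H](CC[C@@H](O[Si](C)(C)C(C)(C)C)[C@@H]2C)[C@@H](O)C1=O | intermediate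
27 | angelic acid, (Z)-2-methylbut-2-enoic acid | C/C=C(/C)C(=O)O | starting material
28 | (Z)-2-methylbut-2-enoic 2,4,6-trichlorobenzoic anhydride | C/C=C(/C)C(=O)OC(=O)c1c(Cl)cc(Cl)cc1Cl | intermediate (not isolated)
29 | 9β-angeloyloxy-3α-(tert-butyldimethylsilyloxy)-10βH-eremophil-11-en-8-one | C=C(C)[C@H]1C[C@@]2(C)[C@H](CC[C@@H](O[Si](C)(C)C(C)(C)C)[C@@H]2C)[C@@H](OC(=O)/C(C)=C\C)C1=O | intermediate
30 | 9β-angeloyloxy-3α-hydroxy-10βH-eremophil-11-en-8-one | C=C(C)[C@H]1C[C@@]2(C)[C@H](CC[C@@H](O)[C@@H]2C)[C@@H](OC(=O)/C(C)=C\C)C1=O | intermediate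
31 | 3-methylbut-2-enoyl chloride | CC(C)=CC(Cl)=O | starting material
32 | (3R,4R,5R,7R,9R,10S)-9β-angeloyloxy-3α-senecioyloxy-10βH-eremophil-11-en-8-one (CNP0164025.2) | C=C(C)[C@H]1C[C@@]2(C)[C@H](CC[C@@H](OC(=O)C=C(C)C)[C@@H]2C)[C@@H](OC(=O)/C(C)=C\C)C1=O | target

**Totals**
Total step count: 21. Longest linear sequence: 21 steps (1 → 32).

**Three steps most likely to fail**

Step 3 (key step). What may go wrong: uncatalysed 1,2-addition or racemic background 1,4-addition of the vinyl Grignard reagent, and slow or incomplete C-methylation of the hindered, aggregated magnesium enolate, so that protonation on work-up returns unmethylated ketone. Fallback, setting out from 5 and coming back at 9: the same copper-catalysed vinyl addition is run, but enolate 8 is silylated (TMSCl, Et3N, HMPA, −78 → 0 °C) and isolated as trimethylsilyl enol ether F1. Methyllithium in THF at 0 °C then unmasks the regiodefined lithium enolate F2. This more reactive enolate is methylated with iodomethane in THF/DMPU, again anti to the vinyl group, to give 9. This separates the conjugate addition from the alkylation and uses the classical regiospecific enolate generation from a silyl enol ether.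

Step 18. What may go wrong: loss of regiocontrol in the enolisation (removal of the doubly activated C7–H, leading to C7 hydroxylation or to migration of the isopropenyl double bond into conjugation) and leakage of facial selectivity at C9. Fallback, setting out from 24 and coming back at 26: ketone 24 is condensed with pyrrolidine (TsOH cat., benzene, water removal) to the less substituted pyrrolidine enamine F5, in which A(1,3) strain keeps the double bond on the C9 side. The enamine is oxidised with 2-(phenylsulfonyl)-3-phenyloxaziridine from the convex β face, and aqueous hydrolysis gives 26. Regiocontrol then rests on enamine thermodynamics, not on kinetic deprotonation.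

Step 12. What may go wrong: over-reaction of the aldol adduct by E1cB dehydration to the conjugated enone, and competing attack of the aldehyde enolate on the ketone. Fallback, setting out from 18 and coming back at 19: the condensation is driven on purpose (KOH, MeOH, 50 °C) to the conjugated enone F3. Weitz–Scheffer epoxidation (H2O2, NaOH, MeOH, 0 °C) gives epoxy ketone F4. Reductive cleavage of its Cα–O bond with SmI2 (THF/MeOH, −78 °C) returns the β-hydroxy ketone 19, with C7 protonated to the equatorial acetyl epimer; the C8 configuration is again of no consequence.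

**Further compounds**
F1 | step 3 | trimethyl{[(3R)-2-[2-(2-methyl-1,3-dioxolan-2-yl)ethyl]-3-vinylcyclohex-1-en-1-yl]oxy}silane | C=C[C@H]1CCCC(O[Si](C)(C)C)=C1CCC1(C)OCCO1
F2 | step 3 | lithium (3R)-2-[2-(2-methyl-1,3-dioxolan-2-yl)ethyl]-3-vinylcyclohex-1-en-1-olate | C=C[C@H]1CCCC([O-])=C1CCC1(C)OCCO1.[Li+]
F3 | step 12 | 3α-(tert-butyldimethylsilyloxy)-13-nor-10βH-eremophila-4(15),7-dien-11-one (7-acetyl-Δ7 enone) | CC(=O)C1=CC[C@H]2CC[C@@H](O[Si](C)(C)C(C)(C)C)C(=C)[C@@]2(C)C1
F4 | step 12 | 7,8-epoxide of F3 (epoxy ketone, epoxide face not specified) | CC(=O)C12OC1C[C@H]1CC[C@@H](O[Si](C)(C)C(C)(C)C)C(=C)[C@@]1(C)C2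
F5 | step 18 | 1-[3α-(tert-butyldimethylsilyloxy)-10βH-eremophila-8,11-dien-8-yl]pyrrolidine | C=C(C)[C@H]1C[C@@]2(C)[C@H](CC[C@@H](O[Si](C)(C)C(C)(C)C)[C@@H]2C)C=C1N1CCCC1
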